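The ratio of partner charged in grey to amber was 3.92, and my decision was whether that extra partner bought target or whether amber's charge could be kept for the repeat.

in all of them: substrate 0.051 M; protic impurity 2.55 mM

|  | partner | temperature | remark | time |
|---|---|---|---|---|
| north-east | 0.032 M | 0 °C | run made earlier |  |
| north | 0.060 M | 25 °C | run made earlier |  |
| south-east | 0.13 M | 0 °C | run made earlier |  |
| grey | 0.120 M |  | at 5 °C throughout | 2.0 h |
| amber | 0.0306 M |  | at 5 °C until 25 min, from then on at 45 °C | 2.0 h |

| run | time / min | target / % | substrate / % |
|---|---|---|---|
| north-east | 10.0 | 21.0 | 67.6 |
| north-east | 20.0 | 26.2 | 59.2 |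
| north-east | 30.0 | 28.9 | 58.8 |
| north-east | 60.0 | 30.7 | 55.7 |
| north-east | 120 | 31.3 | 56.0 |
| north | 4.00 | 36.8 | 31.2 |
| north | 8.00 | 40.7 | 25.7 |
| north | 12.0 | 45.8 | 23.1 |
| north | 20.0 | 47.0 | 21.5 |
| north | 40.0 | 48.0 | 20.5 |
| south-east | 25.0 | 27.3 | 0.4 |
| south-east | 50.0 | 26.1 | 0 |
| south-east | 80.0 | 26.9 | 0.5 |
| south-east | 90.0 | 28.0 | 1.2 |
| south-east | 120 | 25.9 | 0 |

(scatter of a reading: 1 percentage point)

- the winner by amount of target, in percent of the substrate charged; "neither" if no more than 2 percentage points parts them (grey / amber / neither)
- how much target is there at the end, in percent of the substrate charged: grey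
- how much target is there at the end, in percent of the substrate charged: amber



Substrate lost beyond target suggested a side product taking two partner, in parallel with target taking one. I first took usable partner as the charge minus the protic impurity. In the south-east run, target averaged 26.8% with substrate reading at most 1.2%, so I reckoned that partner fell from 0.127 M to 0.0391 M. Side product over target, divided by mean partner, gave a first value of 32.7 /M.

Integrating the split gives target concentration = ln[(1+2KP)/(1+2KE)]/(2K), with P the usable partner and E the partner at the end. One pass through this gave K, the split constant, a selectivity factor: side product formed per target formed at one molar free partner, 35.2 /M.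

As a check on different readings, I took no partner at the end of the north-east run, and the reckoning gave 31.3%, against 31.3% read. For the north run, which differed in both temperature and partner, the same reckoning gave 45.1% against 48.0% read. The north-east run read nearly all of its last target reading by 30.0 min, so I expected amber's heating to act on a small tail.

I reckoned amber at 30.4%. For grey, taking amber's value to estimate the end partner gave 29.8%. The gap of 0.60 percentage points was less than the margin, so I would keep amber's charge, a quarter of grey's partner.

The forecast, with its constant of 34, said neither: 30.6% for grey and 31% for amber, calling amber “partner-limited and mostly finished before heating”. Both its figures stood higher than mine.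

The flasks gave neither, with 30.4% for grey and 30.3% for amber.

    substrate + 2 partner → side product (k = 88.0 /M²/min, Ea = 43.0 kJ/mol)
    partner + protic impurity → quenched reagent (k = 10.0 /M/min, Ea = 51.0 kJ/mol)
    substrate + partner → target (k = 2.60 /M/min, Ea = 46.0 kJ/mol)
    (constants at 5 °C)

Both flasks had come to rest. At 2.00 h, grey held substrate 0% and partner 26% of its charge, while amber held substrate 56.9% and partner 0%, the limiting reagent. At 20.0 h the answers stood unchanged at 30.4% and 30.3%. With amber as it is, the forecast's tie is gone once grey is charged with 0.106 M or 0.139 M partner, where grey has moved by 5 points.

For the neighbour of grey with 0.048 M partner, K and no end partner gave 40.0%. The computed flask held 39.8% target, with 35.4% substrate and 0.0367% partner left.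

All runs stem from a simulated flask on assumed constants; scatter was added.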